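The winter run slows too early. Between 5.00 min and 12.0 min target rises by 0.0133 min⁻¹ of the charge, and between 12.0 min and 25.0 min by 0.00846 min⁻¹, so the later mean rate is lower than the earlier, by a factor of 0.636.

| flask | substrate | partner | remark | time |
|---|---|---|---|---|
| winter | 0.055 M | 1.5 equiv | run made earlier |  |
| north | 0.015 M | 3.00 equiv |  | 40 min |
| south | 0.050 M | 1.00 equiv |  | 40 min |
| north-east | 0.080 M | 1.00 equiv |  | 40 min |
| north-west | 0.050 M | 1.50 equiv |  | 40 min |
| south-west | 0.080 M | 6.00 equiv |  | 40 min |

winter run (percent of the substrate charged): time / min: target / % = 1.50: 0.5; 5.00: 4.1; 8.00: 8.8; 12.0: 13.4; 20.0: 20.4; 25.0: 24.4

(readings scatter by 0.3 percentage points)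



- ranking by amount of target, in percent of the substrate charged, from high to low, at 40 min (north / south / north-east / north-west / south-west)
- the same order at 2.5 h (north / south / north-east / north-west / south-west)
- the amount of target, in percent of the substrate charged of the flask you put first, at 40 min
- the amount of target, in percent of the substrate charged of the flask you put last, at 40 min

Two views of this slowing are in dispute. The forecast reads the flask as “a bimolecular step, substrate + partner, feeding target through a short-lived intermediate”. It gives south-west > north-west > north-east > north > south at 40 min and south-west > north-west > north-east > north > south at 2.5 h, with 90% for the first flask, 23.5% for the last, and 55 % for south at 2.5 h.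

My objection is this. If target alone consumed substrate and partner one for one, the consumption between the readings at 8.00 min and 20.0 min would lower the rate to 0.801 of its value, and the ratio read from the two mean rates is lower than that. So I suppose a partner-free loss beside the partner's step, each first order in what remains.

The rate then fades exponentially. Placing the two mean rates at the middles of their windows gives a fade constant of 0.0451 min⁻¹. Carried forward from the last reading, this estimate puts the level of the winter run near 38.4%. Taking the mean [partner] as the charged 0.0825 M, I get the quantity I carry, the even-split concentration, which is the [partner] at which partner's step and the loss take equal shares (a selectivity factor of one): 0.132 M. With [partner] held at its charged value, target's final share in this reckoning is [partner] / ([partner] + even-split concentration).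

South, at [partner] 0.0500 M, is therefore estimated to level off near 27.4% and to stand at 21.5% at 40 min, which is lower than the forecast's figure. South-west, by the same reckoning, reaches 77.9%, also lower than the forecast.

The simulation gives south-west > north-west > north-east > north > south at 40 min and south-west > north-west > north > north-east > south at 2.5 h, with south-west at 86.2% and south at 18.2%.

    substrate ⇌ intermediate A (K = 1.96, k = 0.0608 min⁻¹)
    substrate ⇌ intermediate B (K = 1.94, k = 0.0795 min⁻¹)
    substrate + partner ⇌ intermediate C (K = 102 L mol⁻¹, k = 0.899 L mol⁻¹ min⁻¹)
    intermediate A → side product (k = 0.0261 min⁻¹)
    partner + intermediate C → target (k = 1.15 L mol⁻¹ min⁻¹)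

South at 40 min went my way: 18.2% lies nearer my figure than the forecast's. At 2.5 h south stands at 33.1%, which is far from 55 % but higher than the 27.4% I gave as its level. South-west, with [partner] above the even-split concentration, is the forecast's region, nearer its number than mine. In south, half of the turnover into intermediate B was done by 2.17 min, and at 20.0 min substrate stood at 14.5% beside intermediate A at 20.4% and intermediate B at 32.1%. From then on side product and target grew together, reaching 18.7% and 18.2% at 40.0 min, while intermediate B still held 27.2%.

Take south again with 4.00 equiv of partner, so [partner] is 0.200 M. The even-split concentration gives a share of 60.2% and 56.5% at 40 min. The flask gave 66.5% of target, with 10.5% of side product.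

All runs come from a simulation for an exercise, noise included.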